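The route rests on cutting the C2–C3 bond of the dihydrofuran ring, the bond between the O1-bearing carbon that carries the isopropenyl group and the carbinol carbon. The unit C3(O)–C2–C(CH3)=CH2 is a homoallylic alcohol, so it is assembled from three pieces at once: an aryl allenyl ether (O1–CH=C=CH2), the ortho-formyl group and a methyl nucleophile. A nickel-catalysed, ligand-controlled methylative cyclization of a 2-(allenyloxy)benzaldehyde with Me2Zn should close the ring, add the vinylic methyl group and set both stereocentres cis in one operation. The acetyl group travels as a 1-ethoxyvinyl group and is released in the work-up. Esterification with angelic acid completes the synthesis.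

Key step: step 5

Remark: the target is read as the cis-(2R,3R) diastereomer (isopropenyl at C2 and angeloyloxy at C3 on the same face of the dihydrofuran ring). Which antipode of the chiral ligand delivers this sense in step 5 has to be settled by a screen.

Step 1
Reactants: 1 2-hydroxy-3,4-dimethoxybenzaldehyde
Product: 2 2-hydroxy-5-iodo-3,4-dimethoxybenzaldehyde
Conditions: NIS (1.05 equiv), TsOH·H2O (10 mol%), MeCN, 0 °C to rt
Reagents that add atoms: N-iodosuccinimide, O=C1CCC(=O)N1I
Why: Electrophilic aromatic iodination should go to C5, the only free position that is para to the phenol and ortho to a methoxy group and at the same time meta to the deactivating formyl group.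

Step 2
Reactants: 2 2-hydroxy-5-iodo-3,4-dimethoxybenzaldehyde; 3 propargyl bromide
Product: 4 5-iodo-3,4-dimethoxy-2-(prop-2-yn-1-yloxy)benzaldehyde
Conditions: K2CO3 (1.5 equiv), DMF, rt
Reagents that add atoms: propargyl bromide 3, C#CCBr
Why: Williamson ether synthesis, in which the acidic salicylaldehyde-type phenoxide displaces bromide from the primary propargylic halide in an SN2 reaction while carbonate is too weak a base to touch the alkyne or the aldehyde.

Step 3
Reactants: 4 5-iodo-3,4-dimethoxy-2-(prop-2-yn-1-yloxy)benzaldehyde; 5 tributyl(1-ethoxyvinyl)stannane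
Product: 6 5-(1-ethoxyvinyl)-3,4-dimethoxy-2-(prop-2-yn-1-yloxy)benzaldehyde
Conditions: Pd(PPh3)4 (5 mol%), toluene, 100 °C; chromatography on Et3N-deactivated silica
Reagents that add atoms: tributyl(1-ethoxyvinyl)stannane 5, C=C(OCC)[Sn](CCCC)(CCCC)CCCC
Why: Stille cross-coupling of the aryl iodide with the α-ethoxyvinylstannane installs the acetyl group in a base-stable masked form, and the neutral conditions free of copper salts and amines should leave the terminal alkyne and the formyl group alone.

Step 4
Reactants: 6 5-(1-ethoxyvinyl)-3,4-dimethoxy-2-(prop-2-yn-1-yloxy)benzaldehyde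
Product: 7 5-(1-ethoxyvinyl)-3,4-dimethoxy-2-(propa-1,2-dien-1-yloxy)benzaldehyde
Conditions: t-BuOK (0.3 equiv), THF, 0 °C; aq. NaHCO3 quench
Reagents that add atoms: none
Why: Base-catalysed propargyl-to-allenyl prototropic isomerization of an aryl propargyl ether, driven by conjugation of the allene with oxygen and run with no enolizable carbonyl group present because the acetyl group is masked as the enol ether.

Step 5
Reactants: 7 5-(1-ethoxyvinyl)-3,4-dimethoxy-2-(propa-1,2-dien-1-yloxy)benzaldehyde; 8 dimethylzinc
Product: 10 1-[(2R,3R)-3-hydroxy-6,7-dimethoxy-2-(prop-1-en-2-yl)-2,3-dihydrobenzofuran-5-yl]ethan-1-one, via cyclized enol ether alcohol 9 (not isolated)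
Conditions: Ni(cod)2 (10 mol%), chiral spirobiindane phosphoramidite of the SIPHOS type (12 mol%), Me2Zn (2.5 equiv), THF, 0 °C; then 0.5 M aq. HCl, THF, 0 °C, 15 min
Reagents that add atoms: dimethylzinc 8, C[Zn]C; water, O
Why: Proposed new method: zerovalent nickel should join the formyl carbon to the oxygen-bearing carbon of the allene by oxidative cyclization to a cis-fused five-membered oxanickelacycle, after which a methyl group passes from zinc to nickel and reductive elimination places it on the central allene carbon, so that ring, carbinol and isopropenyl group arise together. The closest known reaction types are the ligand-free, racemic nickel-catalysed alkylative cyclization of allenyl aldehydes with organozincs, which gives cis-2-alkenylcycloalkanols, and the phosphoramidite-controlled nickel-catalysed alkylative coupling of alkynes with aldehydes and Me2Zn; the combination of a chiral ligand with an oxygen-substituted allene has not been shown. The dihydrofuran ring closes in the 5-exo-trig mode at the carbonyl carbon, the reacting allene C=C bond also lying outside the new ring. C2 and C3 are created in the same bond-forming event: their cis relation follows from the cis ring fusion that the metallacycle demands, and the absolute (2R,3R) sense is imposed by the chiral phosphoramidite on nickel. The step needs bonding at the allene carbon next to oxygen instead of the central or terminal one, reaction of the aldehyde alone, and ligand-bound nickel outpacing any ligand-free nickel; the three-atom tether C3a–C7a–O1 permits a five-membered ring only through the oxygen-bearing carbon, and the second carbonyl group is hidden as the enol ether. Dilute acid in the work-up then hydrolyses the 1-ethoxyvinyl group of 9 to the acetyl group of 10.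

Step 6
Reactants: 10 1-[(2R,3R)-3-hydroxy-6,7-dimethoxy-2-(prop-1-en-2-yl)-2,3-dihydrobenzofuran-5-yl]ethan-1-one; 11 angelic acid
Product: 13 (2R,3R)-5-acetyl-6,7-dimethoxy-2-(prop-1-en-2-yl)-2,3-dihydrobenzofuran-3-yl (Z)-2-methylbut-2-enoate (CNP0113631.1), via mixed anhydride 12 (not isolated)
Conditions: 11 (2 equiv), 2,4,6-trichlorobenzoyl chloride (2 equiv), Et3N (2.2 equiv), toluene, rt; then 10, toluene, 80 °C, no DMAP
Reagents that add atoms: angelic acid 11, C/C=C(/C)C(=O)O
Why: Yamaguchi esterification through the mixed anhydride 12, run without DMAP so that the Z double bond of the angeloyl group should not isomerize to the tigloyl form, and with the C3–O bond left intact so that the configuration at C3 is retained.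

Compound list
1 | 2-hydroxy-3,4-dimethoxybenzaldehyde | O=Cc1ccc(OC)c(OC)c1O | starting material
2 | 2-hydroxy-5-iodo-3,4-dimethoxybenzaldehyde | O=Cc1cc(I)c(OC)c(OC)c1O | intermediate
3 | propargyl bromide (3-bromoprop-1-yne) | C#CCBr | starting material
4 | 5-iodo-3,4-dimethoxy-2-(prop-2-yn-1-yloxy)benzaldehyde | C#CCOc1c(C=O)cc(I)c(OC)c1OC | intermediate
5 | tributyl(1-ethoxyvinyl)stannane | C=C(OCC)[Sn](CCCC)(CCCC)CCCC | starting material
6 | 5-(1-ethoxyvinyl)-3,4-dimethoxy-2-(prop-2-yn-1-yloxy)benzaldehyde | C#CCOc1c(C=O)cc(C(=C)OCC)c(OC)c1OC | intermediate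
7 | 5-(1-ethoxyvinyl)-3,4-dimethoxy-2-(propa-1,2-dien-1-yloxy)benzaldehyde | C=C=COc1c(C=O)cc(C(=C)OCC)c(OC)c1OC | intermediate
8 | dimethylzinc | C[Zn]C | starting material
9 | (2R,3R)-5-(1-ethoxyvinyl)-6,7-dimethoxy-2-(prop-1-en-2-yl)-2,3-dihydrobenzofuran-3-ol, cis, present as its methylzinc alkoxide until the quench | C=C(C)[C@H]1Oc2c(cc(C(=C)OCC)c(OC)c2OC)[C@H]1O | intermediate
10 | 1-[(2R,3R)-3-hydroxy-6,7-dimethoxy-2-(prop-1-en-2-yl)-2,3-dihydrobenzofuran-5-yl]ethan-1-one, cis | C=C(C)[C@H]1Oc2c(cc(C(C)=O)c(OC)c2OC)[C@H]1O | intermediate
11 | angelic acid, (Z)-2-methylbut-2-enoic acid | C/C=C(/C)C(=O)O | starting material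
12 | (Z)-2-methylbut-2-enoic 2,4,6-trichlorobenzoic anhydride | C/C=C(/C)C(=O)OC(=O)c1c(Cl)cc(Cl)cc1Cl | intermediate
13 | (2R,3R)-5-acetyl-6,7-dimethoxy-2-(prop-1-en-2-yl)-2,3-dihydrobenzofuran-3-yl (Z)-2-methylbut-2-enoate (CNP0113631.1) | C=C(C)[C@H]1Oc2c(cc(C(C)=O)c(OC)c2OC)[C@H]1OC(=O)/C(C)=C\C | target

Total step count: 6. Longest linear sequence: 6 steps, from 1 to 13.

Steps most likely to fail

Step 5 (proposed new method). Enantiofacial control may be poor if ligand-free nickel turns over in the background. Bonding may occur at the central or terminal allene carbon, methyl may transfer directly to the formyl group, zerovalent nickel may cleave the allenyl C–O bond, and acid in the work-up may dehydrate the benzylic alcohol towards a benzofuran. The fallback uses known chemistry and takes the absolute configuration from an enzyme instead of the catalyst. It sets out from 7 and returns at 10. Compound 7 is cyclized under the ligand-free conditions known for allenyl aldehydes (Ni(cod)2, Me2Zn, THF, 0 °C), which should give the racemic cis enol ether alcohol F1. Dilute HCl in the work-up should hydrolyse this to the racemic cis keto alcohol F2. A lipase-catalysed kinetic resolution (Candida antarctica lipase B, vinyl acetate, MTBE, 30 °C) is then expected, by the Kazlauskas rule, to acetylate the (2S,3S)-enantiomer to the (2S,3S)-acetate F3, because this enantiomer corresponds to the fast-reacting (R)-1-indanol pattern. The (2R,3R)-alcohol 10 should remain and is separated by chromatography.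

Step 4. tert-Butoxide or the potassium acetylide formed from the terminal alkyne may attack the unprotected formyl group (Tishchenko-type disproportionation, alkynylation) faster than the prototropic shift, and the allenyl ether may oligomerize. The fallback removes every carbonyl group before the base step. It sets out from 6 and returns at 10. Ethylene glycol with catalytic TsOH in toluene under water separation should convert both the formyl group and the 1-ethoxyvinyl group (by addition of the diol and loss of ethanol) into dioxolanes and give the bis(dioxolane) propargyl ether F4. t-BuOK (0.3 equiv) in THF should then give the bis(dioxolane) allenyl ether F5. PPTS in aqueous acetone at rt should release the keto aldehyde allenyl ether F6, the aryl acetals being expected to hydrolyse faster than the electron-poor aryloxyallene. F6 is cyclized under the conditions of step 5 with a neutral NH4Cl work-up and should give 10 directly.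

Step 6. The angeloyl double bond may isomerize from Z to E during activation or acyl transfer, acylation of the hindered cis alcohol may be sluggish, and prolonged heating with amine may cause elimination across C2–C3 towards the benzofuran. The fallback builds the Z alkene on the ester after the acylation. It sets out from 10 and returns at 13. Alcohol 10 is esterified with 2-[bis(2,2,2-trifluoroethoxy)phosphoryl]propanoic acid (DCC, catalytic DMAP, CH2Cl2, 0 °C) to the phosphonate ester F7, a mixture of epimers at the phosphorus-bearing carbon. A Still–Gennari olefination (KHMDS, 1.0 equiv, 18-crown-6, THF, −78 °C, then acetaldehyde) should give the Z-configured angelate 13.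

Further compounds
F1 | step 5 | racemic cis-5-(1-ethoxyvinyl)-6,7-dimethoxy-2-(prop-1-en-2-yl)-2,3-dihydrobenzofuran-3-ol | C=C(C)[C@H]1Oc2c(cc(C(=C)OCC)c(OC)c2OC)[C@H]1O.C=C(C)[C@@H]1Oc2c(cc(C(=C)OCC)c(OC)c2OC)[C@@H]1O
F2 | step 5 | racemic cis-1-[3-hydroxy-6,7-dimethoxy-2-(prop-1-en-2-yl)-2,3-dihydrobenzofuran-5-yl]ethan-1-one | C=C(C)[C@H]1Oc2c(cc(C(C)=O)c(OC)c2OC)[C@H]1O.C=C(C)[C@@H]1Oc2c(cc(C(C)=O)c(OC)c2OC)[C@@H]1O
F3 | step 5 | (2S,3S)-5-acetyl-6,7-dimethoxy-2-(prop-1-en-2-yl)-2,3-dihydrobenzofuran-3-yl acetate | C=C(C)[C@@H]1Oc2c(cc(C(C)=O)c(OC)c2OC)[C@@H]1OC(C)=O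
F4 | step 4 | 2-[5-(1,3-dioxolan-2-yl)-2,3-dimethoxy-4-(prop-2-yn-1-yloxy)phenyl]-2-methyl-1,3-dioxolane | C#CCOc1c(C2OCCO2)cc(C2(C)OCCO2)c(OC)c1OC
F5 | step 4 | 2-[5-(1,3-dioxolan-2-yl)-2,3-dimethoxy-4-(propa-1,2-dien-1-yloxy)phenyl]-2-methyl-1,3-dioxolane | C=C=COc1c(C2OCCO2)cc(C2(C)OCCO2)c(OC)c1OC
F6 | step 4 | 5-acetyl-3,4-dimethoxy-2-(propa-1,2-dien-1-yloxy)benzaldehyde | C=C=COc1c(C=O)cc(C(C)=O)c(OC)c1OC
F7 | step 6 | (2R,3R)-5-acetyl-6,7-dimethoxy-2-(prop-1-en-2-yl)-2,3-dihydrobenzofuran-3-yl 2-[bis(2,2,2-trifluoroethoxy)phosphoryl]propanoate | C=C(C)[C@H]1Oc2c(cc(C(C)=O)c(OC)c2OC)[C@H]1OC(=O)C(C)P(=O)(OCC(F)(F)F)OCC(F)(F)F
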